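The readings are calculated on assumed constants.

Amounts came first. Per starting complex, the flask held 1.00 equiv of incoming ligand and 0.500 of protic impurity, so if each impurity took one ligand, 0.500 remained. I called this the working charge: incoming ligand charged minus protic impurity charged, both as fractions of the starting complex.

| flask | starting complex | incoming ligand | protic impurity | remark | time |
|---|---|---|---|---|---|
| red | 0.25 M | 1.4 equiv | 0.125 M | run made earlier |  |
| green | 0.25 M | 2.2 equiv | 0.125 M | run made earlier |  |
| flask | 0.25 M | 1.00 equiv | 0.125 M |  | 20 min |

- red (time / min: starting complex / %, complex with one exchanged / %, complex with two exchanged / %): 0.833: 68.3, 25.7, 5.8; 2.50: 66.7, 22.3, 11.2; 5.00: 66.1, 20.0, 12.1; 6.00: 67.1, 20.9, 12.4; 10.0: 66.6, 20.0, 11.6; 12.0: 66.5, 20.4, 11.1; 15.0: 67.4, 20.9, 12.4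
- green (time / min: starting complex / %, complex with one exchanged / %, complex with two exchanged / %): 1.33: 53.3, 27.9, 18.2; 2.00: 54.2, 26.7, 20.3; 3.00: 52.9, 25.8, 21.3; 5.00: 53.1, 24.7, 22.0; 6.00: 53.9, 24.3, 21.8; 10.0: 54.1, 24.8, 21.8; 15.0: 53.7, 25.5, 21.7

(readings scatter by 0.5 percentage points)

- how much of the starting complex has reacted by 20 min
- how much complex with one exchanged there is at 20 min, in percent of the starting complex charged
- how much complex with two exchanged there is at 20 min, in percent of the starting complex charged
- amount of complex with one exchanged if the flask were left three thousand times as long, in percent of the starting complex charged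



An error of one part in 10 in the ligand charge would have moved the working charge by 0.100. The same error in the impurity or the starting complex would have moved it by 0.0500, so the ligand charge mattered twice as much. Time mattered early in the red run, where complex with two exchanged rose from 5.8% at 0.833 min to 12.1% at 5.00 min, but from then on it showed no drift beyond the scatter of 0.5 percentage points, with 12.4% at 15.0 min.

I then tested the number on the last rows, taking released ligand equal to ligand used, 45.7% in red and 68.9% in green. With the full ligand charge, the first exchange constant read 0.150 in red and 0.217 in green. With working charges it read 0.320 and 0.324, so I kept the working charge.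

The forecast gave 22.5% reacted, 16.2% and 6.3% of the two products, and 16.2% for the long wait: “Over very long times, I expect no change, though an unseen slow process can't be excluded.”

The flask gave 22.9%, 16.4% and 6.54%, and 0.234% for the long wait.

    starting complex + incoming ligand ⇌ leaving ligand + complex with one exchanged (K = 0.320, k = 0.0740 /M/s)
    complex with one exchanged + incoming ligand ⇌ leaving ligand + complex with two exchanged (K = 0.600, k = 0.0370 /M/s)
    incoming ligand → decomposition product (k = 4.10 × 10⁻⁵ /s)
    protic impurity + incoming ligand → quenched reagent (k = 5.60 /M/s)

At 20 min, free incoming ligand, leaving ligand and decomposition product in the flask summed to 0.500, against the working charge of 0.500. Decomposition product there rose to 0.0218 M by 200 min. The neighbouring flask, with 0.31 M of protic impurity, had a working charge of −0.240. In that neighbour, incoming ligand, the limiting reagent, stood at 0%, protic impurity at 20% of its charge, and complex with one exchanged at 0.862%.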